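## Analysis of the target

The target is a 2,3-dihydrobenzofuran in which benzene ring A is fused to the oxygen ring B (O1, C2, C3, C3a, C7a). C2 carries a 4-hydroxyphenyl group (ring C), C3 a 3,5-dihydroxyphenyl group (ring D), C4 a free hydroxyl and C6 a 2-(4-hydroxyphenyl)ethyl chain. The two stereocenters, C2 and C3, are adjacent, both S, and hold their aryl groups trans across ring B. C2 is a benzylic ether carbon conjugated to a para oxygen, so the O1–C2 bond ionises easily in acid. That endangers late steps, but it also means C2 can be formed last under the control of C3, leaving C3 as the only center that must be made enantioselectively and then kept from losing its proton. The five phenols are electron-rich; four are carried as methyl ethers and the one on C4, like O1, is created late. The hard part is ring A, a 1,2,3,5-tetrasubstituted benzene whose carbon substituent (C3 on C3a) sits between two oxygens, a crowded place for bond formation to a finished arene. The route rests on the pattern around ring A: oxygen on C4 and C7a, carbon on C3a and C6, hydrogen on C5 and C7. With boron standing in for the C4 oxygen and silicon for the C7a oxygen, ring A is the sum of three alkynes (C3a≡C4, C7a≡C7, C5≡C6), and the silicon can be tied to the oxygen on C2.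

## Retrosynthetic reasoning

**20 to 19.** The four O–methyl bonds on rings C and D and on the chain arene are cut. Methyl ethers are the smallest groups that pass through organozinc, organolithium, peroxide and acid steps unchanged. The forward step is a global demethylation that must not open ring B irreversibly.

**19 to 18.** The O1–C2 bond of ring B is cut. C2 is a 4-methoxybenzylic carbon, so the alcohol in 18 ionises under mild acid. The resorcinol in 18 is symmetric about the C3a–C6 axis, so either hydroxyl closes the same ring and nothing has to be differentiated. The forward closure must give the trans isomer, which the aryl group on C3 enforces. The gain is that the C2 configuration of every earlier intermediate is irrelevant.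

**18 to 17.** The C4–O and C7a–O bonds are traced back to a C4–B and a C7a–Si bond, and the C2 hydroxyl to the Si–O link. Both oxidations are ipso, so positions fixed in 17 are carried over. One operation has to convert both bonds and release the C2 alcohol.

**17 to 14 and 16.** This is the key disconnection: C3a–C7a, C4–C5 and C6–C7 are cut, taking ring A apart into three alkynes. The cuts fall there because each piece is then simple. The C3a≡C4 alkyne already carries C3 and C2, the C7a≡C7 alkyne is an ethynyl group on silicon, and the C5≡C6 alkyne carries the chain. The Si–O tether of 14 makes the first coupling intramolecular and closes a temporary oxasilacycle. The forward cyclotrimerisation has to place the chain of 16 on C6 and not on C5.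

**16 to 15.** The alkyne carbon C5 is removed; 16 is the one-carbon homologue of aldehyde 15.

**14 to 10 and 13, then 10 to 8 and 7.** The Si–O bond is cut to alcohol 10 and chlorosilane 13, itself from 11 and 12. The C–B bond of 10 goes back to the terminal alkyne 8, and 8 to its C-silylated form 7. Boron is put on before the silyl ether because 13 carries its own acidic alkyne hydrogen, which a later metalation could not spare.

**7 to 4 and 5, then 4 to 3 to 1 and 2.** The C2–C3 bond is cut between aldehyde 5 and a chiral allenylzinc 6, which comes from mesylate 4. The configuration of C3 is then derived by stereospecific steps from the carbinol center of 3, made by asymmetric alkynylation of 1 with 2. The forward addition must transfer chirality cleanly to C3; the diastereoselectivity at the carbinol carbon is of no consequence.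

## Alternatives that were turned down

**Alternative 1:** Benzannulation of a cyclobutenone with a siloxyalkyne (Danheiser benzannulation).
- **Disconnection.** Ring A is cut at C3a–C7a, C4–C5 and C7–C7a into cyclobutenone A1 (C5, C6, C7, C7a and the chain) and siloxyalkyne A2 (C3a and C4 with C3 and C2 attached).
- **Forward key step.** Heating A1 with A2 triggers ring opening of A1, [2+2] addition of the ynol ether, a second ring opening and a 6π closure at C7–C7a. The product A3 is the resorcinol with C7a as a phenol and C4 as a silyl ether.
- **For.** Both ring A oxygens arrive as oxygen, so no oxidation step is needed. The substitution pattern is fixed by the polarity of the ynol ether and the pericyclic sequence, not by a steric preference at a metal. On certainty of regiochemistry this alternative is stronger than the chosen route.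
- **Against.** A2 needs the same stereodefined alkyne as 8 and then conversion of the terminal alkyne into a hydrolytically fragile silyl ynol ether. The annulation needs prolonged heating next to the benzylic, propargylic C3–H, and the alkyne is branched at C3, which slows the [2+2] step. A1 costs two or three further steps from 16. The differentiation of the two oxygens is bought for nothing, because the resorcinol is symmetric.
- **Comparison.** The step count is no lower. The chosen route gives up the built-in regiochemistry and pays one oxidation step, and in return forms ring A at room temperature under neutral conditions in which C3 is safe.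

**Alternative 2:** Three-component conjunctive coupling at C2 and C3.
- **Disconnection.** The C2–ring C and C3–ring D bonds are cut. Ring A is present from the start in alkenylboronate A4; ring C comes from aryllithium A5 and ring D from aryl triflate A6.
- **Forward key step.** A5 adds to the boron of A4. Under Pd(OAc)2 with a chiral bisphosphine the arylpalladium from A6 adds to C3 while the anisyl group shifts from boron to C2, giving boronic ester A7. Oxidation of the C–B bond, deprotection and acid closure would follow, so C2 is re-set as in the chosen route.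
- **For.** It is the most convergent plan: three simple arenes, no ring synthesis, and C3 set by the catalyst in the bond-forming step. On convergence and step count it is stronger than the chosen route.
- **Against.** The alkene carbon of A4 that becomes C3 carries a 2,6-dioxygenated aryl group. The metallate shift would have to create a diaryl-substituted carbon between two ortho substituents, where direct cross-coupling of the alkenyl group and poor facial control are the expected competitors.
- **Comparison.** Reactivity, regiochemistry and enantioselectivity all ride on one crowded step. The chosen route sets C3 early by chirality transfer from a carbinol, and its risky step creates no stereocenter.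

**Alternative 3:** Brønsted-acid cycloisomerisation of a triarylethene.
- **Disconnection.** The O1–C2 bond and the C3–H bond are removed, leading back to triarylethene A8 with free hydroxyls on ring A and ring C.
- **Forward key step.** A chiral phosphoric acid protonates C3 of A8. The resulting cation at C2 is a protonated para-quinone methide of ring C, and a ring A hydroxyl adds to C2 within the ion pair to give A9.
- **For.** It is the shortest route, an atom-economic isomerisation that sets both centers in one catalytic step. On step economy it is clearly stronger.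
- **Against.** C3, the center that persists, is made by protonating an alkene carbon that bears two aryl groups of similar size (ring A and ring D). The protonation is reversible, so any selectivity can leak back through A8. Free electron-rich phenols beside a quinone methide invite oligomerisation, and A9 still needs demethylation.
- **Comparison.** The chosen route is about twice as long. In exchange, the C3 configuration comes from a well-understood asymmetric carbonyl addition and stereospecific transfer, not from an untested facial discrimination.

Key step: step 9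

## Route

Remark on the chemistry: C2 is re-formed in step 11, so only C3 has to be carried in enantiopure form; the diastereomer ratio at the carbinol carbon of 7 does not reach the target.

Assumption: with (S)-BINOL the alkynyl group is delivered to the Si face of 1, as expected for aromatic aldehydes with this catalyst type; (R)-BINOL would be used if the sense proved opposite.

Step 1
Reactants: 1 3,5-dimethoxybenzaldehyde; 2 trimethylsilylacetylene
Product: 3 (R)-1-(3,5-dimethoxyphenyl)-3-(trimethylsilyl)prop-2-yn-1-ol
Conditions: 2 (3 equiv), Et2Zn (3 equiv), Cy2NH (5 mol%), (S)-BINOL (20 mol%), Ti(OiPr)4 (50 mol%), Et2O, rt; NH4Cl (aq)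
Reagents that add atoms: none
Why: Catalytic asymmetric alkynylzinc addition to an aromatic aldehyde (BINOL–Ti(OiPr)4 type): the alkynylzinc formed from 2 and Et2Zn is transferred inside the chiral titanium binaphtholate to the Si face of 1, which sets the carbinol center as R. Aromatic aldehydes are the favoured substrates of this catalyst.

Step 2
Reactants: 3 (R)-1-(3,5-dimethoxyphenyl)-3-(trimethylsilyl)prop-2-yn-1-ol
Product: 4 (R)-1-(3,5-dimethoxyphenyl)-3-(trimethylsilyl)prop-2-yn-1-yl methanesulfonate
Conditions: MsCl, Et3N, CH2Cl2, −78 → −40 °C; cold aqueous work-up, used crude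
Reagents that add atoms: methanesulfonyl chloride, CS(=O)(=O)Cl
Why: O-Sulfonylation leaves the C–O bond intact, so the configuration is retained. The two meta methoxy groups do not stabilise a benzylic cation, so the mesylate should survive a cold work-up and immediate use.

Step 3
Reactants: 4 (R)-1-(3,5-dimethoxyphenyl)-3-(trimethylsilyl)prop-2-yn-1-yl methanesulfonate; 5 4-methoxybenzaldehyde
Product: 7 (1S,2S)-2-(3,5-dimethoxyphenyl)-1-(4-methoxyphenyl)-4-(trimethylsilyl)but-3-yn-1-ol, via allenyl(ethyl)zinc 6 (not isolated)
Conditions: Pd(OAc)2 (5 mol%), PPh3 (5 mol%), Et2Zn (3 equiv), THF, −78 → −20 °C; NH4Cl (aq)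
Reagents that add atoms: none
Why: Palladium-catalysed zinc umpolung of a propargylic mesylate followed by SE2' addition to an aldehyde: zerovalent palladium displaces the mesylate anti (SN2'), and transmetalation with retention gives the axially chiral allenylzinc 6. Addition of 6 to 5 through a closed six-membered transition state transfers the axial chirality to C3 (net inversion at the former carbinol carbon) and places the anisyl group anti to the aryl group, which gives the anti alcohol.

Step 4
Reactants: 7 (1S,2S)-2-(3,5-dimethoxyphenyl)-1-(4-methoxyphenyl)-4-(trimethylsilyl)but-3-yn-1-ol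
Product: 8 (1S,2R)-2-(3,5-dimethoxyphenyl)-1-(4-methoxyphenyl)but-3-yn-1-ol
Conditions: K2CO3 (0.3 equiv), MeOH, 0 °C
Reagents that add atoms: none
Why: Methanolysis of the alkynyl C–Si bond (protodesilylation). At 0 °C with substoichiometric carbonate the benzylic, propargylic C3–H should not be removed, so C3 is kept; the descriptor changes only because the priorities change.

Step 5
Reactants: 8 (1S,2R)-2-(3,5-dimethoxyphenyl)-1-(4-methoxyphenyl)but-3-yn-1-ol
Product: 10 (1S,2S)-2-(3,5-dimethoxyphenyl)-1-(4-methoxyphenyl)-4-(4,4,5,5-tetramethyl-1,3,2-dioxaborolan-2-yl)but-3-yn-1-ol, via lithium alkynylborate 9 (not isolated)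
Conditions: n-BuLi (2.05 equiv), THF, −78 °C; iPrOBpin (1.1 equiv), −78 °C; HCl in Et2O (2.05 equiv), −78 °C → rt
Reagents that add atoms: 2-isopropoxy-4,4,5,5-tetramethyl-1,3,2-dioxaborolane, CC(C)OB1OC(C)(C)C(C)(C)O1
Why: Standard borylation of a terminal alkyne: deprotonation of O–H and the acetylenic C–H, capture of the acetylide by boron to give ate complex 9, and anhydrous protonolysis to the alkynyl pinacolboronate. The acid is kept stoichiometric and cold so that the 4-methoxybenzylic alcohol does not ionise.

Step 6
Reactants: 11 ethynylmagnesium bromide; 12 dichlorodimethylsilane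
Product: 13 chloro(ethynyl)dimethylsilane
Conditions: 12 (3 equiv), THF, 0 °C → rt, slow addition of 11; fractional distillation
Reagents that add atoms: none
Why: Monosubstitution of a dichlorosilane by a Grignard reagent; excess 12 and inverse addition suppress the second substitution.

Step 7
Reactants: 10 (1S,2S)-2-(3,5-dimethoxyphenyl)-1-(4-methoxyphenyl)-4-(4,4,5,5-tetramethyl-1,3,2-dioxaborolan-2-yl)but-3-yn-1-ol; 13 chloro(ethynyl)dimethylsilane
Product: 14 ({(1S,2S)-2-(3,5-dimethoxyphenyl)-1-(4-methoxyphenyl)-4-(4,4,5,5-tetramethyl-1,3,2-dioxaborolan-2-yl)but-3-yn-1-yl}oxy)(ethynyl)dimethylsilane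
Conditions: imidazole (2 equiv), CH2Cl2, 0 °C; filtration, non-aqueous work-up
Reagents that add atoms: none
Why: O-Silylation of a secondary alcohol with a small, reactive chlorosilane. Anhydrous, mildly basic conditions leave the C(sp)–B bond and both stereocenters untouched.

Step 8
Reactants: 15 3-(4-methoxyphenyl)propanal
Product: 16 4-(4-methoxyphenyl)but-1-yne
Conditions: dimethyl (1-diazo-2-oxopropyl)phosphonate, K2CO3, MeOH, rt
Reagents that add atoms: dimethyl (1-diazo-2-oxopropyl)phosphonate, COP(=O)(OC)C(=[N+]=[N-])C(C)=O
Why: Seyferth–Gilbert homologation in its Ohira–Bestmann form: the diazomethylphosphonate anion released by methanolysis adds to the aldehyde, and the resulting alkylidene carbene rearranges to the terminal alkyne.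

Step 9
Reactants: 14 ({(1S,2S)-2-(3,5-dimethoxyphenyl)-1-(4-methoxyphenyl)-4-(4,4,5,5-tetramethyl-1,3,2-dioxaborolan-2-yl)but-3-yn-1-yl}oxy)(ethynyl)dimethylsilane; 16 4-(4-methoxyphenyl)but-1-yne
Product: 17 (3S,4S)-4-(3,5-dimethoxyphenyl)-3-(4-methoxyphenyl)-7-[2-(4-methoxyphenyl)ethyl]-1,1-dimethyl-5-(4,4,5,5-tetramethyl-1,3,2-dioxaborolan-2-yl)-3,4-dihydro-1H-2,1-benzoxasiline
Conditions: Cp*RuCl(cod) (10 mol%), 16 (3 equiv), ClCH2CH2Cl, rt, 14 added over 6 h
Reagents that add atoms: none
Why: Loss of cod from the divalent ruthenium precatalyst lets the Cp*RuCl fragment bind both alkynes of 14, and oxidative cyclisation joins C3a to C7a to give a bicyclic ruthenacyclopentadiene (formally tetravalent ruthenium) bonded to the metal at C4 and C7. This intramolecular coupling of the tethered 1,7-diyne is the closure of the six-membered oxasilacycle (C7a, Si, O, C2, C3, C3a). Alkyne 16 then coordinates and inserts, and reductive elimination forms C4–C5 and C6–C7, so ring A closes as the last event of a formal [2+2+2] cycloaddition and the catalyst is released. The closest known reaction type is the Cp*RuCl(cod)-catalysed cycloaddition of tethered diynes bearing a boronate on one terminus with terminal alkynes, which gives the meta-substituted arylboronate; cyclotrimerisations of silyl-ether-tethered diynes are the second point of reference. No stereocenter is formed: C2 and C3 are sp3 atoms of the tether, and the neutral, room-temperature conditions offer no path for epimerisation. The step needs chemoselectivity for the cross-reaction over self-trimerisation of 16 and regioselectivity for the chain on C6. The first is secured by the tether, which makes the initial coupling intramolecular, supported by slow addition of 14 into an excess of 16. The second is secured by the steric contrast between the boryl-bearing C4 and the unsubstituted C7 of the ruthenacycle, which places the substituted carbon of 16 next to C7.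

Step 10
Reactants: 17 (3S,4S)-4-(3,5-dimethoxyphenyl)-3-(4-methoxyphenyl)-7-[2-(4-methoxyphenyl)ethyl]-1,1-dimethyl-5-(4,4,5,5-tetramethyl-1,3,2-dioxaborolan-2-yl)-3,4-dihydro-1H-2,1-benzoxasiline
Product: 18 2-[(1S,2S)-1-(3,5-dimethoxyphenyl)-2-hydroxy-2-(4-methoxyphenyl)ethyl]-5-[2-(4-methoxyphenyl)ethyl]benzene-1,3-diol
Conditions: H2O2 (30% aq), KF, KHCO3, THF/MeOH 1:1, rt → 40 °C
Reagents that add atoms: hydrogen peroxide, OO
Why: Boronate oxidation and Tamao–Fleming oxidation in one operation: hydroperoxide adds to boron and to the fluoride-activated alkoxysilane, and aryl shifts from boron and silicon to oxygen place the hydroxyls on C4 and C7a without change of position. The Si–O–C2 link is cleaved to the C2 alcohol, and neither stereocenter is involved.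

Step 11
Reactants: 18 2-[(1S,2S)-1-(3,5-dimethoxyphenyl)-2-hydroxy-2-(4-methoxyphenyl)ethyl]-5-[2-(4-methoxyphenyl)ethyl]benzene-1,3-diol
Product: 19 (2S,3S)-3-(3,5-dimethoxyphenyl)-2-(4-methoxyphenyl)-6-[2-(4-methoxyphenyl)ethyl]-2,3-dihydro-1-benzofuran-4-ol
Conditions: TFA (2 equiv), CH2Cl2 (0.01 M), −20 → 0 °C
Reagents that add atoms: none
Why: Acid-mediated SN1 cycloetherification: the 4-methoxybenzylic alcohol ionises to a planar cation at C2, which is trapped by either of the two equivalent ortho hydroxyls to close the five-membered ring B. The aryl group on C3 directs the anisyl group to the opposite face, and reversible ionisation of O1–C2 lets the more stable trans isomer accumulate, so C2 ends as S under the control of C3. High dilution and low temperature hold back intermolecular Friedel–Crafts alkylation and loss of the C3 proton.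

Step 12
Reactants: 19 (2S,3S)-3-(3,5-dimethoxyphenyl)-2-(4-methoxyphenyl)-6-[2-(4-methoxyphenyl)ethyl]-2,3-dihydro-1-benzofuran-4-ol
Product: 20 (2S,3S)-3-(3,5-dihydroxyphenyl)-2-(4-hydroxyphenyl)-6-[2-(4-hydroxyphenyl)ethyl]-2,3-dihydro-1-benzofuran-4-ol
Conditions: BBr3 (10 equiv), CH2Cl2, −78 → 0 °C; MeOH, then H2O
Reagents that add atoms: none
Why: Lewis-acid cleavage of the four aryl methyl ethers. The target has a saturated chain and no stilbene double bond, and trans is the stable arrangement on ring B, so a reversible opening of O1–C2 should return to the same isomer.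

## Compound list

1 | 3,5-dimethoxybenzaldehyde | COc1cc(C=O)cc(OC)c1 | starting material
2 | trimethylsilylacetylene | C#C[Si](C)(C)C | starting material
3 | (R)-1-(3,5-dimethoxyphenyl)-3-(trimethylsilyl)prop-2-yn-1-ol | O[C@@H](C#C[Si](C)(C)C)c1cc(OC)cc(OC)c1 | intermediate
4 | (R)-1-(3,5-dimethoxyphenyl)-3-(trimethylsilyl)prop-2-yn-1-yl methanesulfonate | CS(=O)(=O)O[C@@H](C#C[Si](C)(C)C)c1cc(OC)cc(OC)c1 | intermediate
5 | 4-methoxybenzaldehyde | COc1ccc(C=O)cc1 | starting material
6 | (aS)-[3-(3,5-dimethoxyphenyl)-1-(trimethylsilyl)propa-1,2-dien-1-yl](ethyl)zinc, not isolated | CC[Zn]C([Si](C)(C)C)=[C@@]=C([H])c1cc(OC)cc(OC)c1 | intermediate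
7 | (1S,2S)-2-(3,5-dimethoxyphenyl)-1-(4-methoxyphenyl)-4-(trimethylsilyl)but-3-yn-1-ol | O[C@H](c1ccc(OC)cc1)[C@H](C#C[Si](C)(C)C)c1cc(OC)cc(OC)c1 | intermediate
8 | (1S,2R)-2-(3,5-dimethoxyphenyl)-1-(4-methoxyphenyl)but-3-yn-1-ol | O[C@H](c1ccc(OC)cc1)[C@H](C#C)c1cc(OC)cc(OC)c1 | intermediate
9 | dilithium salt of the alkoxide and alkynyl(isopropoxy)pinacolborate derived from 8, not isolated | [Li]O[C@H](c1ccc(OC)cc1)[C@H](C#C[B-]1(OC(C)C)OC(C)(C)C(C)(C)O1)c1cc(OC)cc(OC)c1.[Li+] | intermediate
10 | (1S,2S)-2-(3,5-dimethoxyphenyl)-1-(4-methoxyphenyl)-4-(4,4,5,5-tetramethyl-1,3,2-dioxaborolan-2-yl)but-3-yn-1-ol | O[C@H](c1ccc(OC)cc1)[C@H](C#CB1OC(C)(C)C(C)(C)O1)c1cc(OC)cc(OC)c1 | intermediate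
11 | ethynylmagnesium bromide | C#C[Mg]Br | starting material
12 | dichlorodimethylsilane | C[Si](C)(Cl)Cl | starting material
13 | chloro(ethynyl)dimethylsilane | C#C[Si](C)(C)Cl | intermediate
14 | ({(1S,2S)-2-(3,5-dimethoxyphenyl)-1-(4-methoxyphenyl)-4-(4,4,5,5-tetramethyl-1,3,2-dioxaborolan-2-yl)but-3-yn-1-yl}oxy)(ethynyl)dimethylsilane | C#C[Si](C)(C)O[C@H](c1ccc(OC)cc1)[C@H](C#CB1OC(C)(C)C(C)(C)O1)c1cc(OC)cc(OC)c1 | intermediate
15 | 3-(4-methoxyphenyl)propanal | COc1ccc(CCC=O)cc1 | starting material
16 | 4-(4-methoxyphenyl)but-1-yne | COc1ccc(CCC#C)cc1 | intermediate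
17 | (3S,4S)-4-(3,5-dimethoxyphenyl)-3-(4-methoxyphenyl)-7-[2-(4-methoxyphenyl)ethyl]-1,1-dimethyl-5-(4,4,5,5-tetramethyl-1,3,2-dioxaborolan-2-yl)-3,4-dihydro-1H-2,1-benzoxasiline | COc1ccc(CCc2cc(B4OC(C)(C)C(C)(C)O4)c3c(c2)[Si](C)(C)O[C@H](c2ccc(OC)cc2)[C@H]3c2cc(OC)cc(OC)c2)cc1 | intermediate
18 | 2-[(1S,2S)-1-(3,5-dimethoxyphenyl)-2-hydroxy-2-(4-methoxyphenyl)ethyl]-5-[2-(4-methoxyphenyl)ethyl]benzene-1,3-diol | COc1ccc(CCc2cc(O)c(c(O)c2)[C@H](c2cc(OC)cc(OC)c2)[C@H](O)c2ccc(OC)cc2)cc1 | intermediate
19 | (2S,3S)-3-(3,5-dimethoxyphenyl)-2-(4-methoxyphenyl)-6-[2-(4-methoxyphenyl)ethyl]-2,3-dihydro-1-benzofuran-4-ol | COc1ccc(CCc2cc(O)c3c(c2)O[C@H](c2ccc(OC)cc2)[C@H]3c2cc(OC)cc(OC)c2)cc1 | intermediate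
20 | (2S,3S)-3-(3,5-dihydroxyphenyl)-2-(4-hydroxyphenyl)-6-[2-(4-hydroxyphenyl)ethyl]-2,3-dihydro-1-benzofuran-4-ol | Oc1ccc(CCc2cc(O)c3c(c2)O[C@H](c2ccc(O)cc2)[C@H]3c2cc(O)cc(O)c2)cc1 | target

## Step count and least certain steps

Total: 12 steps. Longest linear sequence: 10 steps (steps 1, 2, 3, 4, 5, 7, 9, 10, 11, 12); steps 6 and 8 supply 13 and 16.

**Step 9 (key step).** The oxidative cyclisation of the 1,7-diyne may be slow, because the Si–C and Si–O bonds are long and the boryl terminus is hindered. Self-trimerisation of 16 or intermolecular coupling of the ethynylsilane would then take over, and regiocontrol at the insertion could also leak. The fallback replaces the isolated silyl ether by a temporary boron–oxygen tether assembled in the flask, whose shorter bonds bring the alkynes closer. It sets out from 10 and 11. Compound 11 and B(OiPr)3, followed by HCl in Et2O, would give diisopropyl ethynylboronate F1. Exchange of one isopropoxy group of F1 with the hydroxyl of 10 would give the boron-tethered diyne F2, which is not isolated. Cp*RuCl(cod) and 16 would convert F2 into the cyclic boronic ester F3, with boron on C7a. Oxidation of both C–B bonds of F3 with H2O2 and NaOH would give 18, where the fallback rejoins the route, bypassing 13, 14 and 17.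

**Step 3.** The aryl-substituted allenylpalladium and allenylzinc intermediates may racemise before they add to 5, and 4 may ionise before oxidative addition; either process erodes the enantiomeric purity of C3. The fallback uses a configurationally stable allenylboron reagent. It sets out from 3: methyl chloroformate and pyridine would give the methyl carbonate F4. Copper-catalysed anti SN2' borylation (B2pin2, CuOtBu, Xantphos, THF) would give the allenylboronate F5. Heating F5 with 5 in toluene would give 7 through the same closed transition state, and the fallback rejoins the route at 7.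

**Step 11.** The C2 cation may lose the C3 proton and be reprotonated, which erodes the configuration at C3, or it may alkylate the resorcinol ring of a second molecule. The fallback closes ring B by SN2 displacement under neutral conditions. It sets out from 18: PPh3 and diisopropyl azodicarboxylate in THF at 0 °C would give, with inversion at C2, the cis-dihydrobenzofuran F6. Brief exposure of F6 to a catalytic amount of TFA would epimerise C2 within the closed ring to give 19, where the fallback rejoins the route.

**Step 12.** BBr3 may open ring B at O1–C2 and the opened cation may then eliminate or alkylate an arene; cleavage of all four ethers may also stall. The fallback is nucleophilic demethylation with NaSEt in DMF at 130 °C, which avoids a Lewis acid altogether. It sets out from 19 and arrives directly at 20; it makes no new compound (entry F0).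

## Further compounds

F1 | step 9 | diisopropyl ethynylboronate | C#CB(OC(C)C)OC(C)C
F2 | step 9 | isopropyl (1S,2S)-2-(3,5-dimethoxyphenyl)-1-(4-methoxyphenyl)-4-(4,4,5,5-tetramethyl-1,3,2-dioxaborolan-2-yl)but-3-yn-1-yl ethynylboronate | C#CB(OC(C)C)O[C@H](c1ccc(OC)cc1)[C@H](C#CB1OC(C)(C)C(C)(C)O1)c1cc(OC)cc(OC)c1
F3 | step 9 | (3S,4S)-4-(3,5-dimethoxyphenyl)-1-isopropoxy-3-(4-methoxyphenyl)-7-[2-(4-methoxyphenyl)ethyl]-5-(4,4,5,5-tetramethyl-1,3,2-dioxaborolan-2-yl)-3,4-dihydro-1H-2,1-benzoxaborinine | COc1ccc(CCc2cc(B4OC(C)(C)C(C)(C)O4)c3c(c2)B(OC(C)C)O[C@H](c2ccc(OC)cc2)[C@H]3c2cc(OC)cc(OC)c2)cc1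
F4 | step 3 | (R)-1-(3,5-dimethoxyphenyl)-3-(trimethylsilyl)prop-2-yn-1-yl methyl carbonate | COC(=O)O[C@@H](C#C[Si](C)(C)C)c1cc(OC)cc(OC)c1
F5 | step 3 | (aR)-2-[3-(3,5-dimethoxyphenyl)-1-(trimethylsilyl)propa-1,2-dien-1-yl]-4,4,5,5-tetramethyl-1,3,2-dioxaborolane | CC1(C)OB(OC1(C)C)C([Si](C)(C)C)=[C@@]=C([H])c1cc(OC)cc(OC)c1
F6 | step 11 | (2R,3S)-3-(3,5-dimethoxyphenyl)-2-(4-methoxyphenyl)-6-[2-(4-methoxyphenyl)ethyl]-2,3-dihydro-1-benzofuran-4-ol (cis) | COc1ccc(CCc2cc(O)c3c(c2)O[C@@H](c2ccc(OC)cc2)[C@H]3c2cc(OC)cc(OC)c2)cc1
F0 | step 12 | none | none
A1 | alternative 1 | 3-[2-(4-methoxyphenyl)ethyl]cyclobut-2-en-1-one | O=C1CC(CCc2ccc(OC)cc2)=C1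
A2 | alternative 1 | tert-butyl{[(1S,2S)-2-(3,5-dimethoxyphenyl)-1-(4-methoxyphenyl)-4-(triisopropylsilyloxy)but-3-yn-1-yl]oxy}dimethylsilane | CC(C)[Si](OC#C[C@H](c1cc(OC)cc(OC)c1)[C@H](O[Si](C)(C)C(C)(C)C)c1ccc(OC)cc1)(C(C)C)C(C)C
A3 | alternative 1 | 2-[(1S,2S)-2-(tert-butyldimethylsilyloxy)-1-(3,5-dimethoxyphenyl)-2-(4-methoxyphenyl)ethyl]-5-[2-(4-methoxyphenyl)ethyl]-3-(triisopropylsilyloxy)phenol | COc1ccc(CCc2cc(O[Si](C(C)C)(C(C)C)C(C)C)c(c(O)c2)[C@H](c2cc(OC)cc(OC)c2)[C@H](O[Si](C)(C)C(C)(C)C)c2ccc(OC)cc2)cc1
A4 | alternative 2 | (E)-2-{2-[2,6-bis(methoxymethoxy)-4-[2-(4-methoxyphenyl)ethyl]phenyl]ethenyl}-4,4,5,5-tetramethyl-1,3,2-dioxaborolane | COCOc1cc(CCc2ccc(OC)cc2)cc(OCOC)c1/C=C/B1OC(C)(C)C(C)(C)O1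
A5 | alternative 2 | 4-methoxyphenyllithium | [Li]c1ccc(OC)cc1
A6 | alternative 2 | 3,5-dimethoxyphenyl trifluoromethanesulfonate | COc1cc(OC)cc(OS(=O)(=O)C(F)(F)F)c1
A7 | alternative 2 | pinacol boronic ester of the 1,2,2-triarylethyl unit, boron on C2 | COc1ccc(CCc2cc(OCOC)c(c(OCOC)c2)[C@H](c2cc(OC)cc(OC)c2)[C@@H](B2OC(C)(C)C(C)(C)O2)c2ccc(OC)cc2)cc1
A8 | alternative 3 | (Z)-2-[1-(3,5-dimethoxyphenyl)-2-(4-hydroxyphenyl)ethenyl]-5-[2-(4-methoxyphenyl)ethyl]benzene-1,3-diol | COc1ccc(CCc2cc(O)c(/C(=C\c3ccc(O)cc3)c3cc(OC)cc(OC)c3)c(O)c2)cc1
A9 | alternative 3 | (2S,3S)-3-(3,5-dimethoxyphenyl)-2-(4-hydroxyphenyl)-6-[2-(4-methoxyphenyl)ethyl]-2,3-dihydro-1-benzofuran-4-ol | COc1ccc(CCc2cc(O)c3c(c2)O[C@H](c2ccc(O)cc2)[C@H]3c2cc(OC)cc(OC)c2)cc1
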